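The target is the C2–C3 hydrate of a flat 2-benzylchromone, and the hemiketal carbon C2 of the pyranone ring is its only stereocentre. The route therefore traces the hemiketal back to a cis-fused 2,3-epoxychromanone, made by enantioface-selective nucleophilic epoxidation of the C2=C3 bond of the vinylogous ester. That single operation forms the C2–O and C3–O bonds, the oxirane ring and the C2 configuration. Neutral hydrogenolysis then removes only the C3 oxygen, together with all four benzyl groups. The precursor is the per-benzylated chromone carrying the heptyl chain on ring A and the benzyl orsellinate unit (ring B) on the C2 methylene, assembled by Claisen acylation and cyclodehydration.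

Key step: step 6

Remarks on the chemistry:
- 5-Heptylbenzene-1,3-diol is taken as a catalogue compound.
- C2 of the target is a hemiketal carbon that could racemise by ring opening to the achiral 1,3-diketone; it is assumed to hold its configuration under neutral, aprotic conditions at or below room temperature, so no acid or base is used after step 6.
- The facial sense of a cinchona salt on a 2-substituted chromone cannot be predicted with confidence; the pseudoenantiomer used in step 6 is the one that proves to deliver 13.
- The structures of the chromone and of the epoxide were checked against the target: the epoxide is (1aR,7aS), cis-fused, and carries the C2 oxygen where the target carries its hydroxyl; no correction is needed.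

Step 1
Reactants: 1 orsellinic acid
Product: 2 benzyl 2,4-bis(benzyloxy)-6-methylbenzoate
Conditions: BnBr (3.3 equiv), K2CO3, DMF, 50 °C
Reagents that add atoms: benzyl bromide, BrCc1ccccc1
Why: Exhaustive Williamson-type O-benzylation (carboxylate and both phenoxides alkylated by SN2) is the standard protection of orsellinic acid, and it is run warm rather than hot so that the β-resorcylic acid does not decarboxylate before it is esterified.

Step 2
Reactants: 2 benzyl 2,4-bis(benzyloxy)-6-methylbenzoate
Product: 4 {3,5-bis(benzyloxy)-2-[(benzyloxy)carbonyl]phenyl}acetic acid, via lithiated ester 3 (not isolated)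
Conditions: LiN(i-Pr)2 (1.2 equiv), THF, −78 °C (ester added to base); CO2 (g), −78 °C to rt; aq. HCl
Reagents that add atoms: carbon dioxide, O=C=O
Why: Lateral lithiation of an ortho-toluate followed by carboxylation: the ester acidifies the ortho methyl group vinylogously, LiN(i-Pr)2 removes that proton at −78 °C faster than it can attack the doubly ortho-substituted ester, and the benzylic anion traps CO2 to give the homophthalic half ester with the two carboxyl groups already differentiated.

Step 3
Reactants: 5 5-heptylbenzene-1,3-diol
Product: 7 1-(2,4-dihydroxy-6-heptylphenyl)ethan-1-one, via ketiminium chloride 6 (not isolated)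
Conditions: MeCN, ZnCl2, HCl (g), Et2O, 0 °C; then H2O, reflux
Reagents that add atoms: acetonitrile, CC#N; water, O
Why: Houben–Hoesch acylation: the activated nitrile attacks the resorcinol at C4, para to one hydroxyl, ortho to the other and next to the heptyl chain (the orientation established for orcinol), and hydrolysis of the ketiminium salt gives the aryl methyl ketone; any symmetrical 2-acyl isomer should be removable by crystallisation or chromatography.

Step 4
Reactants: 7 1-(2,4-dihydroxy-6-heptylphenyl)ethan-1-one
Product: 8 1-[4-(benzyloxy)-2-heptyl-6-hydroxyphenyl]ethan-1-one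
Conditions: BnBr (1.05 equiv), K2CO3 (1.2 equiv), acetone, reflux
Reagents that add atoms: benzyl bromide, BrCc1ccccc1
Why: Regioselective Williamson etherification: the hydroxyl ortho to the acetyl group is locked in a hydrogen bond to the carbonyl and is far less nucleophilic, so one equivalent of benzyl bromide should alkylate only the para hydroxyl.

Step 5
Reactants: 4 {3,5-bis(benzyloxy)-2-[(benzyloxy)carbonyl]phenyl}acetic acid; 8 1-[4-(benzyloxy)-2-heptyl-6-hydroxyphenyl]ethan-1-one
Product: 12 benzyl 2,4-bis(benzyloxy)-6-{[7-(benzyloxy)-5-heptyl-4-oxo-4H-chromen-2-yl]methyl}benzoate, via acyl imidazolide 9 (not isolated), via dilithium dienolate 10 (not isolated), via beta-diketone 11 (not isolated)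
Conditions: 4, CDI, THF, rt; separately 8, LiN(SiMe3)2 (4.5 equiv), THF, −78 °C; imidazolide solution added, −78 to −20 °C; AcOH quench; crude diketone, TsOH·H2O (cat.), toluene, 70 °C
Reagents that add atoms: none
Why: Crossed Claisen condensation followed by acid-catalysed chromone cyclodehydration: the pre-formed phenoxide–enolate dianion is C-acylated by the acyl imidazolide (an enolised acyl donor still delivers the same 1,3-diketone through its ketene), the excess amide base absorbs the acidic imidazole and diketone protons, the doubly ortho-substituted benzyl ester is too hindered to be attacked in the cold, and TsOH then closes the phenol onto the distal ketone and dehydrates the hemiketal to the chromone.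

Step 6
Reactants: 12 benzyl 2,4-bis(benzyloxy)-6-{[7-(benzyloxy)-5-heptyl-4-oxo-4H-chromen-2-yl]methyl}benzoate
Product: 13 benzyl 2,4-bis(benzyloxy)-6-{[(1aR,7aS)-4-(benzyloxy)-6-heptyl-7-oxo-7,7a-dihydro-1aH-oxireno[2,3-b]chromen-1a-yl]methyl}benzoate (the (2R,3S)-2,3-epoxychroman-4-one in chromanone numbering)
Conditions: cumene hydroperoxide (2 equiv), N-[4-(trifluoromethyl)benzyl]cinchoninium or -cinchonidinium bromide (10 mol %, pseudoenantiomer giving 1aR,7aS), aq. KOH (1 M, 0.5 equiv), toluene, 0 °C, Ar; neutral work-up, crude product used directly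
Reagents that add atoms: cumene hydroperoxide, CC(C)(OO)c1ccccc1
Why: Proposed new method: the ammonium-paired cumylperoxide anion adds to C2, the β-carbon of the vinylogous ester, and the C3 enolate so formed displaces cumyloxide from the proximal peroxide oxygen, a Weitz–Scheffer epoxidation whose closest known relatives are the chiral phase-transfer epoxidation of chalcones and of 2-unsubstituted isoflavones and the racemic alkaline-peroxide epoxidation of chromones; what is new is asymmetric delivery to a fully substituted β-carbon in this substrate class. The oxirane closes 3-exo-tet at oxygen and can only be cis-fused to the pyranone ring, so the two new stereocentres are linked and one face choice decides both. The configuration at C2, and with it C3, is set by the chiral cation, which is expected to hold the C4 carbonyl through its C9 hydroxyl and to shield one face of the planar chromone; the substrate is achiral and exerts no bias of its own. The step needs chemoselectivity for conjugate addition over deprotonation of the acidic C2–CH2–aryl methylene and over perhydrolysis of the benzyl ester: the hydroperoxide is kept in excess over KOH so that the only base in the organic phase is the weakly basic peroxide anion, air is excluded, and the ester is shielded by its two ortho substituents. The acetal-like epoxide should tolerate base but not acid, hence the neutral work-up and direct use.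

Step 7
Reactants: 13 benzyl 2,4-bis(benzyloxy)-6-{[(1aR,7aS)-4-(benzyloxy)-6-heptyl-7-oxo-7,7a-dihydro-1aH-oxireno[2,3-b]chromen-1a-yl]methyl}benzoate
Product: 14 2-{[(2R)-5-heptyl-2,7-dihydroxy-4-oxo-3,4-dihydro-2H-chromen-2-yl]methyl}-4,6-dihydroxybenzoic acid
Conditions: H2 (1 atm), 10% Pd/C, EtOAc, 0 °C to rt; filtration, evaporation below rt, no acid or base
Reagents that add atoms: none
Why: Catalytic hydrogenolysis: palladium cleaves the C3–O bond of the α,β-epoxy ketone (the bond α to the carbonyl, as in the known conversion of epoxy ketones into aldols) and the four benzylic C–O bonds, while the C2–O bond is not activated and is never broken, so C2 keeps its R configuration and the hemiketal hydroxyl appears under neutral conditions.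

Compound list
1 | orsellinic acid (2,4-dihydroxy-6-methylbenzoic acid) | Cc1cc(O)cc(O)c1C(=O)O | starting material
2 | benzyl 2,4-bis(benzyloxy)-6-methylbenzoate | Cc1cc(OCc2ccccc2)cc(OCc2ccccc2)c1C(=O)OCc1ccccc1 | intermediate
3 | benzyl 2,4-bis(benzyloxy)-6-(lithiomethyl)benzoate | [Li]Cc1cc(OCc2ccccc2)cc(OCc2ccccc2)c1C(=O)OCc1ccccc1 | intermediate
4 | {3,5-bis(benzyloxy)-2-[(benzyloxy)carbonyl]phenyl}acetic acid | OC(=O)Cc1cc(OCc2ccccc2)cc(OCc2ccccc2)c1C(=O)OCc1ccccc1 | intermediate
5 | 5-heptylbenzene-1,3-diol (5-heptylresorcinol) | CCCCCCCc1cc(O)cc(O)c1 | starting material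
6 | 1-(2,4-dihydroxy-6-heptylphenyl)ethan-1-iminium chloride | CCCCCCCc1cc(O)cc(O)c1C(C)=[NH2+].[Cl-] | intermediate
7 | 1-(2,4-dihydroxy-6-heptylphenyl)ethan-1-one | CCCCCCCc1cc(O)cc(O)c1C(C)=O | intermediate
8 | 1-[4-(benzyloxy)-2-heptyl-6-hydroxyphenyl]ethan-1-one | CCCCCCCc1cc(OCc2ccccc2)cc(O)c1C(C)=O | intermediate
9 | benzyl 2,4-bis(benzyloxy)-6-[2-(1H-imidazol-1-yl)-2-oxoethyl]benzoate | O=C(Cc1cc(OCc2ccccc2)cc(OCc2ccccc2)c1C(=O)OCc1ccccc1)n1ccnc1 | intermediate
10 | dilithium 5-(benzyloxy)-3-heptyl-2-(1-oxidoethenyl)phenolate | CCCCCCCc1cc(OCc2ccccc2)cc([O-])c1C(=C)[O-].[Li+].[Li+] | intermediate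
11 | benzyl 2,4-bis(benzyloxy)-6-{4-[4-(benzyloxy)-2-heptyl-6-hydroxyphenyl]-2,4-dioxobutyl}benzoate | CCCCCCCc1cc(OCc2ccccc2)cc(O)c1C(=O)CC(=O)Cc1cc(OCc2ccccc2)cc(OCc2ccccc2)c1C(=O)OCc1ccccc1 | intermediate
12 | benzyl 2,4-bis(benzyloxy)-6-{[7-(benzyloxy)-5-heptyl-4-oxo-4H-chromen-2-yl]methyl}benzoate | CCCCCCCc1cc(OCc2ccccc2)cc2oc(Cc3cc(OCc4ccccc4)cc(OCc4ccccc4)c3C(=O)OCc3ccccc3)cc(=O)c12 | intermediate
13 | benzyl 2,4-bis(benzyloxy)-6-{[(1aR,7aS)-4-(benzyloxy)-6-heptyl-7-oxo-7,7a-dihydro-1aH-oxireno[2,3-b]chromen-1a-yl]methyl}benzoate | CCCCCCCc1cc(OCc2ccccc2)cc2c1C(=O)[C@H]3[C@@](O3)(Cc1cc(OCc3ccccc3)cc(OCc3ccccc3)c1C(=O)OCc1ccccc1)O2 | intermediate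
14 | 2-{[(2R)-5-heptyl-2,7-dihydroxy-4-oxo-3,4-dihydro-2H-chromen-2-yl]methyl}-4,6-dihydroxybenzoic acid | CCCCCCCc1cc(O)cc2c1C(=O)C[C@@](O)(Cc1cc(O)cc(O)c1C(=O)O)O2 | target

Total step count: 7
Longest linear sequence: 5 steps (1, 2, 5, 6, 7 from orsellinic acid; equally 3, 4, 5, 6, 7 from 5-heptylresorcinol)

Steps most likely to fail

1. Step 6 (Proposed new method). The peroxide may fail to add at the fully substituted C2. The peroxide adduct may lose the ring phenoxide instead of closing the oxirane. The C2 methylene may be deprotonated and oxidised, or facial selectivity may be poor. Fallback, using known chemistry: from 12, electrophilic epoxidation with dimethyldioxirane (acetone/CH2Cl2, 0 °C), the established route to chromone and flavone 2,3-epoxides, should give the racemic epoxide. This is 13 together with its mirror image, benzyl 2,4-bis(benzyloxy)-6-{[(1aS,7aR)-4-(benzyloxy)-6-heptyl-7-oxo-7,7a-dihydro-1aH-oxireno[2,3-b]chromen-1a-yl]methyl}benzoate F1. Preparative HPLC on a chiral stationary phase with a neutral eluent should separate the enantiomers, and the route is rejoined at 13.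

2. Step 5. Proton transfer from the acyl donor to the enolate may outrun C-acylation, or the diketone enolate may attack the ortho ester (naphthol or isocoumarin formation) before acid closes the chromone. Fallback: from 8, condensation with N,N-dimethylformamide dimethyl acetal (toluene, 100 °C) should give the enaminone (2E)-1-[4-(benzyloxy)-2-heptyl-6-hydroxyphenyl]-3-(dimethylamino)prop-2-en-1-one F2. HCl in CH2Cl2 should close it to 7-(benzyloxy)-5-heptyl-4H-chromen-4-one F3. The lithiated ester 3 (from 2 and LiN(i-Pr)2, THF, −78 °C) is then added 1,4 to F3 at C2, and the enolate is trapped with Me3SiCl before it can attack the ester. This should give racemic benzyl 2,4-bis(benzyloxy)-6-({7-(benzyloxy)-5-heptyl-4-[(trimethylsilyl)oxy]-2H-chromen-2-yl}methyl)benzoate F4. Saegusa–Ito oxidation with Pd(OAc)2 in MeCN restores the C2=C3 double bond, and the route is rejoined at 12.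

3. Step 7. Early loss of the benzyl ester may free a carboxylic acid that opens the acid-labile epoxy acetal before its C3–O bond is reduced. The free hemiketal may also dehydrate to the chromone or open to the diketone on prolonged contact with the catalyst. Fallback: from 13, single-electron reduction with SmI2 (THF/MeOH, −90 °C), the standard conversion of α,β-epoxy ketones into β-hydroxy ketones, cleaves the C3–O bond while all benzyl groups are still in place. It should give benzyl 2,4-bis(benzyloxy)-6-{[(2R)-7-(benzyloxy)-5-heptyl-2-hydroxy-4-oxo-3,4-dihydro-2H-chromen-2-yl]methyl}benzoate F5. Hydrogenolysis of F5 (H2, 10% Pd/C, EtOAc, 0 °C) then removes the four benzyl groups, and the route is rejoined at 14.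

Further compounds
F1 | step 6 | benzyl 2,4-bis(benzyloxy)-6-{[(1aS,7aR)-4-(benzyloxy)-6-heptyl-7-oxo-7,7a-dihydro-1aH-oxireno[2,3-b]chromen-1a-yl]methyl}benzoate | CCCCCCCc1cc(OCc2ccccc2)cc2c1C(=O)[C@@H]3[C@](O3)(Cc1cc(OCc3ccccc3)cc(OCc3ccccc3)c1C(=O)OCc1ccccc1)O2
F2 | step 5 | (2E)-1-[4-(benzyloxy)-2-heptyl-6-hydroxyphenyl]-3-(dimethylamino)prop-2-en-1-one | CCCCCCCc1cc(OCc2ccccc2)cc(O)c1C(=O)/C=C/N(C)C
F3 | step 5 | 7-(benzyloxy)-5-heptyl-4H-chromen-4-one | CCCCCCCc1cc(OCc2ccccc2)cc2occc(=O)c12
F4 | step 5 | benzyl 2,4-bis(benzyloxy)-6-({7-(benzyloxy)-5-heptyl-4-[(trimethylsilyl)oxy]-2H-chromen-2-yl}methyl)benzoate (racemic) | CCCCCCCc1cc(OCc2ccccc2)cc2OC(Cc3cc(OCc4ccccc4)cc(OCc4ccccc4)c3C(=O)OCc3ccccc3)C=C(O[Si](C)(C)C)c12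
F5 | step 7 | benzyl 2,4-bis(benzyloxy)-6-{[(2R)-7-(benzyloxy)-5-heptyl-2-hydroxy-4-oxo-3,4-dihydro-2H-chromen-2-yl]methyl}benzoate | CCCCCCCc1cc(OCc2ccccc2)cc2c1C(=O)C[C@@](O)(Cc1cc(OCc3ccccc3)cc(OCc3ccccc3)c1C(=O)OCc1ccccc1)O2
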